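**Strategy.** The flavone is assembled at the bond between C2 of the pyranone ring (ring C) and C1′ of the dimethoxyphenyl ring (ring B). The key step exploits the C2–H of a 5,7-diprotected chromone. It is the most acidic C–H (vinylic, next to O1, β to the C4 carbonyl), so direct zincation and Negishi coupling join the chromone to an aryl bromide that already carries the complete erythro arylglycerol β-ether, with no handle on the chromone. The bromide arises from an Evans syn-glycolate aldol (threo) and a double Mitsunobu acetylation that inverts the benzylic carbon C7 to erythro and protects both alcohols at once.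

Key step: step 6

Remark: side-chain atoms are numbered C7 (benzylic carbinol carbon), C8 (carbon bearing the aryl ether oxygen) and C9 (CH2OH); compounds 1, 2, 4 and 10 are taken as catalogue chemicals.

**Step 1**
Reactants: 1 4-bromo-2,6-dimethoxyphenol; 2 (S)-4-benzyl-3-(chloroacetyl)oxazolidin-2-one
Product: 3 (S)-4-benzyl-3-[(4-bromo-2,6-dimethoxyphenoxy)acetyl]oxazolidin-2-one
Conditions: K2CO3, NaI (cat.), acetone, 50 °C
Reagents that add atoms: none
Why: Williamson ether synthesis with Finkelstein catalysis, in which the phenoxide of 1 should displace the halide at the doubly activated α-carbon of the imide much faster than it attacks an imide carbonyl, and no stereocentre is touched.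

**Step 2**
Reactants: 3 (S)-4-benzyl-3-[(4-bromo-2,6-dimethoxyphenoxy)acetyl]oxazolidin-2-one; 4 4-(triisopropylsilyloxy)benzaldehyde
Product: 7 (S)-4-benzyl-3-[(2S,3R)-2-(4-bromo-2,6-dimethoxyphenoxy)-3-hydroxy-3-(4-triisopropylsilyloxyphenyl)propanoyl]oxazolidin-2-one, via (Z)-dibutylboron enolate 5 (not isolated), via dibutylboron aldolate 6 (not isolated)
Conditions: Bu2BOTf, iPr2NEt, CH2Cl2, −78 to 0 °C; then 4, −78 to 0 °C; then pH 7 phosphate buffer, MeOH, 30% H2O2, 0 °C
Reagents that add atoms: none
Why: Evans syn-aldol reaction, in which the (Z)-boron enolate should react through a closed chair-like transition state on the enolate face opposite the benzyl group of the (S)-auxiliary, setting C8 and C7 together as the syn (threo) pair.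

**Step 3**
Reactants: 7 the syn-aldol imide
Product: 8 (1R,2R)-2-(4-bromo-2,6-dimethoxyphenoxy)-1-(4-triisopropylsilyloxyphenyl)propane-1,3-diol
Conditions: LiBH4, MeOH (1 equiv), THF, 0 °C
Reagents that add atoms: none
Why: Reductive cleavage of the N-acyl oxazolidinone by hydride attack at the exocyclic carbonyl should release the primary alcohol C9 and the recoverable auxiliary without touching C7 or C8 (the descriptor at C8 changes only because the priorities change).

**Step 4**
Reactants: 8 the threo 1,3-diol
Product: 9 (1S,2R)-2-(4-bromo-2,6-dimethoxyphenoxy)-1-(4-triisopropylsilyloxyphenyl)propane-1,3-diyl diacetate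
Conditions: PPh3, DIAD, AcOH (3 equiv each), THF, 0 °C to rt
Reagents that add atoms: acetic acid CC(=O)O
Why: Double Mitsunobu esterification, in which acetate should displace both alkoxyphosphonium groups, simply acetylating the primary C9 and inverting the benzylic C7 from R to S by SN2 attack, so that the threo diol becomes the protected erythro isomer in one operation.

**Step 5**
Reactants: 10 5,7-dihydroxy-4H-chromen-4-one
Product: 11 4-oxo-4H-chromene-5,7-diyl bis(2,2-dimethylpropanoate)
Conditions: PivCl, Et3N, DMAP (cat.), CH2Cl2, 0 °C to rt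
Reagents that add atoms: pivaloyl chloride CC(C)(C)C(=O)Cl
Why: DMAP-catalysed O-acylation of both phenols should give pivalates that have no α-hydrogen and a hindered carbonyl, hence survive the zinc amide of step 6 and fall in the same methanolysis as the acetates.

**Step 6**
Reactants: 11 4-oxo-4H-chromene-5,7-diyl bis(2,2-dimethylpropanoate); 9 the erythro aryl bromide diacetate
Product: 13 (1S,2R)-2-{4-[5,7-bis(pivaloyloxy)-4-oxo-4H-chromen-2-yl]-2,6-dimethoxyphenoxy}-1-(4-triisopropylsilyloxyphenyl)propane-1,3-diyl diacetate, via chromon-2-ylzinc chloride 12 (not isolated)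
Conditions: TMPZnCl·LiCl, THF, 25 °C; then 9, Pd(OAc)2 (cat.), SPhos, THF, 50 °C
Reagents that add atoms: none
Why: TMPZnCl·LiCl should remove the C2–H of ring C, the most acidic C–H of 11 because the carbanion is vinylic, adjacent to the ring oxygen O1 and β to the C4 carbonyl, giving the alkenylzinc 12, which tolerates the pivalates. Zerovalent palladium formed from Pd(OAc)2 and SPhos then inserts into the C1′–Br bond of 9, and transmetalation from zinc followed by reductive elimination forges the C2–C1′ bond; the closest known reaction type is the zinc amide C–H metalation of chromones followed by Negishi cross-coupling. No ring is closed and no stereocentre is formed; C7 and C8 carry no acidic hydrogen and should pass unchanged through the neutral conditions. The step needs metalation at C2 in preference to C3, which is secured by leaving out any Lewis acid (MgCl2, BF3) that would steer the base to C3 through carbonyl coordination. It also needs oxidative addition at the aryl bromide in preference to the benzylic acetate, which the electron-rich biaryl phosphine at 50 °C should provide, while the mild organozinc leaves the four esters and the silyl ether intact.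

**Step 7**
Reactants: 13 the fully protected flavone
Product: 15 2-(4-{[(1S,2R)-1,3-dihydroxy-1-(4-hydroxyphenyl)propan-2-yl]oxy}-3,5-dimethoxyphenyl)-5,7-dihydroxy-4H-chromen-4-one, via phenol triisopropylsilyl ether 14 (not isolated)
Conditions: K2CO3, MeOH–THF, 0 °C to rt; then AcOH, Bu4NF, THF, rt
Reagents that add atoms: none
Why: Base-mediated transesterification should remove the two acetates and two pivalates while the robust aryl triisopropylsilyl ether stays, so that the benzylic acetate at C7 is gone before the para-phenol is unmasked (no quinone-methide elimination that would scramble C7), and buffered fluoride desilylation then frees the last phenol near neutrality.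

**Compound list**
1 | 4-bromo-2,6-dimethoxyphenol | COc1cc(Br)cc(OC)c1O | starting material
2 | (S)-4-benzyl-3-(chloroacetyl)oxazolidin-2-one | O=C(CCl)N1C(=O)OC[C@@H]1Cc1ccccc1 | starting material
3 | (S)-4-benzyl-3-[(4-bromo-2,6-dimethoxyphenoxy)acetyl]oxazolidin-2-one | COc1cc(Br)cc(OC)c1OCC(=O)N1C(=O)OC[C@@H]1Cc1ccccc1 | intermediate
4 | 4-(triisopropylsilyloxy)benzaldehyde | O=Cc1ccc(O[Si](C(C)C)(C(C)C)C(C)C)cc1 | starting material
5 | (Z)-dibutylboron enolate of 3 (aryloxy group cis to the boron-bound oxygen) | CCCCB(CCCC)O/C(=C\Oc1c(OC)cc(Br)cc1OC)N1C(=O)OC[C@@H]1Cc1ccccc1 | intermediate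
6 | O-dibutylboryl aldolate of 7 | COc1cc(Br)cc(OC)c1O[C@H](C(=O)N1C(=O)OC[C@@H]1Cc1ccccc1)[C@H](OB(CCCC)CCCC)c1ccc(O[Si](C(C)C)(C(C)C)C(C)C)cc1 | intermediate
7 | (S)-4-benzyl-3-[(2S,3R)-2-(4-bromo-2,6-dimethoxyphenoxy)-3-hydroxy-3-(4-triisopropylsilyloxyphenyl)propanoyl]oxazolidin-2-one (syn aldol) | COc1cc(Br)cc(OC)c1O[C@H](C(=O)N1C(=O)OC[C@@H]1Cc1ccccc1)[C@H](O)c1ccc(O[Si](C(C)C)(C(C)C)C(C)C)cc1 | intermediate
8 | (1R,2R)-2-(4-bromo-2,6-dimethoxyphenoxy)-1-(4-triisopropylsilyloxyphenyl)propane-1,3-diol (threo) | COc1cc(Br)cc(OC)c1O[C@H](CO)[C@H](O)c1ccc(O[Si](C(C)C)(C(C)C)C(C)C)cc1 | intermediate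
9 | (1S,2R)-2-(4-bromo-2,6-dimethoxyphenoxy)-1-(4-triisopropylsilyloxyphenyl)propane-1,3-diyl diacetate (erythro) | COc1cc(Br)cc(OC)c1O[C@H](COC(C)=O)[C@@H](OC(C)=O)c1ccc(O[Si](C(C)C)(C(C)C)C(C)C)cc1 | intermediate
10 | 5,7-dihydroxy-4H-chromen-4-one (5,7-dihydroxychromone) | O=c1ccoc2cc(O)cc(O)c12 | starting material
11 | 4-oxo-4H-chromene-5,7-diyl bis(2,2-dimethylpropanoate) | CC(C)(C)C(=O)Oc1cc(OC(=O)C(C)(C)C)c2c(=O)ccoc2c1 | intermediate
12 | [4-oxo-5,7-bis(pivaloyloxy)-4H-chromen-2-yl]zinc chloride (LiCl complex) | CC(C)(C)C(=O)Oc1cc(OC(=O)C(C)(C)C)c2c(=O)cc([Zn]Cl)oc2c1 | intermediate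
13 | (1S,2R)-2-{4-[5,7-bis(pivaloyloxy)-4-oxo-4H-chromen-2-yl]-2,6-dimethoxyphenoxy}-1-(4-triisopropylsilyloxyphenyl)propane-1,3-diyl diacetate | COc1cc(-c2cc(=O)c3c(OC(=O)C(C)(C)C)cc(OC(=O)C(C)(C)C)cc3o2)cc(OC)c1O[C@H](COC(C)=O)[C@@H](OC(C)=O)c1ccc(O[Si](C(C)C)(C(C)C)C(C)C)cc1 | intermediate
14 | 2-(4-{[(1S,2R)-1,3-dihydroxy-1-(4-triisopropylsilyloxyphenyl)propan-2-yl]oxy}-3,5-dimethoxyphenyl)-5,7-dihydroxy-4H-chromen-4-one | COc1cc(-c2cc(=O)c3c(O)cc(O)cc3o2)cc(OC)c1O[C@H](CO)[C@@H](O)c1ccc(O[Si](C(C)C)(C(C)C)C(C)C)cc1 | intermediate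
15 | 2-(4-{[(1S,2R)-1,3-dihydroxy-1-(4-hydroxyphenyl)propan-2-yl]oxy}-3,5-dimethoxyphenyl)-5,7-dihydroxy-4H-chromen-4-one (erythro, 7S,8R) | COc1cc(-c2cc(=O)c3c(O)cc(O)cc3o2)cc(OC)c1O[C@H](CO)[C@@H](O)c1ccc(O)cc1 | target

**Step count and risks**
Total steps: 7. Longest linear sequence: 6 (steps 1, 2, 3, 4, 6, 7).

Steps most likely to fail:

1. Step 6. Metalation may occur away from C2 (at C3 or on ring A), the metalated pyranone may open, or a slow cross-coupling may let the zinc amide attack the acetates. The fallback reverses the polarity and avoids chromone metalation. It sets out from 9: Miyaura borylation (B2pin2, PdCl2(dppf), KOAc, dioxane, 80 °C) should give the arylboronic acid pinacol ester F1. Oxidative boron-Heck arylation of 11 with F1 (Pd(OCOCF3)2, 5-nitro-1,10-phenanthroline, O2, DMSO, 80–100 °C) follows. An aryl complex of divalent palladium adds across the O1–C2=C3–C4=O enone with the aryl group going to C2, and β-hydride elimination restores the double bond. The sequence should come back to the route at 13.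

2. Step 4. The electron-rich benzylic alkoxyphosphonium ion may ionise (loss of stereospecificity at C7), eliminate toward the aryl enol ether, or the free 1,3-diol may divert through a cyclic phosphorane or oxetane. The fallback replaces SN2 inversion by oxidation and diastereoselective reduction. It sets out from 8: selective oxidation of the benzylic alcohol with DDQ (CH2Cl2, rt) should give the ketol F2. Reduction with Zn(BH4)2 (Et2O, −20 °C) under chelation control between the carbonyl and the α-aryloxy oxygen (non-basic, so C8 should hold) should favour the erythro diol F3; any threo isomer formed is 8 itself and can be recycled. Acetylation (Ac2O, pyridine, DMAP) should come back to the route at 9.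

3. Step 1. Acyl transfer from the imide to the hindered, doubly ortho-substituted phenoxide (loss of the auxiliary) may compete with O-alkylation. The fallback builds the ether before the imide. It sets out from 1: alkylation with bromoacetic acid (NaOH, H2O, reflux; then HCl) should give (4-bromo-2,6-dimethoxyphenoxy)acetic acid F4. Activation with pivaloyl chloride and Et3N (THF, −20 °C) gives the mixed pivalic anhydride F5, which is N-acylated in the same flask by (S)-4-benzyloxazolidin-2-one and LiCl. This should come back to the route at 3.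

**Further compounds**
F1 | step 6 | (1S,2R)-2-[2,6-dimethoxy-4-(4,4,5,5-tetramethyl-1,3,2-dioxaborolan-2-yl)phenoxy]-1-(4-triisopropylsilyloxyphenyl)propane-1,3-diyl diacetate | COc1cc(B2OC(C)(C)C(C)(C)O2)cc(OC)c1O[C@H](COC(C)=O)[C@@H](OC(C)=O)c1ccc(O[Si](C(C)C)(C(C)C)C(C)C)cc1
F2 | step 4 | (R)-2-(4-bromo-2,6-dimethoxyphenoxy)-3-hydroxy-1-(4-triisopropylsilyloxyphenyl)propan-1-one | COc1cc(Br)cc(OC)c1O[C@H](CO)C(=O)c1ccc(O[Si](C(C)C)(C(C)C)C(C)C)cc1
F3 | step 4 | (1S,2R)-2-(4-bromo-2,6-dimethoxyphenoxy)-1-(4-triisopropylsilyloxyphenyl)propane-1,3-diol (erythro) | COc1cc(Br)cc(OC)c1O[C@H](CO)[C@@H](O)c1ccc(O[Si](C(C)C)(C(C)C)C(C)C)cc1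
F4 | step 1 | (4-bromo-2,6-dimethoxyphenoxy)acetic acid | COc1cc(Br)cc(OC)c1OCC(=O)O
F5 | step 1 | (4-bromo-2,6-dimethoxyphenoxy)acetic pivalic anhydride | COc1cc(Br)cc(OC)c1OCC(=O)OC(=O)C(C)(C)C
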